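13.2% of the charge is the number to watch in the new flask: f, the fraction of the charge that stands as intermediate on its plateau.

| flask | substrate | remark | time |
|---|---|---|---|
| Thursday's | 13 mM | run made earlier |  |
| Wednesday's | 30 mM | run made earlier |  |
| flask | 20 mM |  | 2.0 h |

| run | time / min | side product / % | target / % | substrate / % | over-reaction product / % | intermediate / % |
|---|---|---|---|---|---|---|
| Thursday's | 6.00 | 1.5 | 0.6 | 93.4 | 0 | 6.3 |
| Thursday's | 20.0 | 9.3 | 1.9 | 79.3 | 0.9 | 14.5 |
| Thursday's | 30.0 | 17.7 | 0.9 | 63.4 | 0.4 | 15.4 |
| Thursday's | 50.0 | 34.7 | 1.9 | 44.3 | 0 | 18.7 |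
| Thursday's | 80.0 | 47.7 | 6.0 | 25.9 | 0.9 | 19.4 |
| Thursday's | 90.0 | 50.2 | 4.2 | 22.0 | 0 | 19.1 |
| Thursday's | 120 | 57.7 | 7.1 | 12.1 | 0.8 | 18.1 |
| Wednesday's | 10.0 | 6.1 | 1.3 | 85.4 | 1.3 | 8.0 |
| Wednesday's | 15.0 | 11.9 | 0 | 80.8 | 1.1 | 8.4 |
| Wednesday's | 20.0 | 16.2 | 1.0 | 72.7 | 0 | 9.8 |
| Wednesday's | 30.0 | 29.0 | 0 | 59.4 | 0 | 11.1 |
| Wednesday's | 50.0 | 45.2 | 2.1 | 40.6 | 0 | 9.7 |
| Wednesday's | 80.0 | 63.8 | 2.6 | 23.7 | 0 | 11.2 |
| Wednesday's | 120 | 73.8 | 4.6 | 11.0 | 0 | 9.8 |

(scatter of a reading: 1 percentage point)

1. the largest share of what was charged as substrate, at 2.0 h belongs to (intermediate / substrate / over-reaction product / side product / target)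
2. the largest share itself, whichever of these holds it, in percent of the substrate charged

- percentages count the substrate that a species holds: one side product counts as two
- a reading or a percentage of target counts all its forms, free or not
- a reading or a percentage of substrate is of its free form alone

We get f from the balance of the intermediate. In Thursday's run it goes from 19.4% to 18.1% between 80.0 min and 120 min, while the substrate falls from 25.9% to 12.1%. So we take its making and its using to both go with the substrate, which then cancels from the balance (a quasi-steady state). At 120 min the runs hold intermediate at 2.35 mM and 2.94 mM, and f is their mean over the new flask's charge.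

Is f enough? Charge minus substrate minus intermediate overshoots the side product by 12 percentage points on Thursday and 5.4 points on Wednesday, so it is not. But at 120 min Wednesday's run stands above Thursday's in side product by 1.94 times what it stands below it in intermediate. Along that line we reckon side product in the new flask at 2.0 h at 67.1%, the largest share.

The forecast says side product at 67%, holding that the intermediate “forms from substrate and is consumed by reacting with substrate to give the side product”. The flask gives side product at 66.9%, with intermediate at 13.3%.

    substrate → intermediate (k = 0.620 /h)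
    intermediate → target (k = 0.230 /h)
    target → over-reaction product (k = 0.110 /h)
    substrate + target ⇌ idle adduct, settled at all times (K = 670 /M)
    substrate + intermediate → side product (k = 180 /M/h)

In the neighbour flask, charged with 80 mM of substrate, the same plateau gives f of 3.31%, and the line gives side product at 86.4%. At 2.00 h that flask holds intermediate at 3.87% and side product at 84.0%, which is 2.4 points below the line.

The runs stem from a simulated flask for an exercise.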